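## Retrosynthetic overview
1. The (3S)-isoflavan comes from the racemic isoflavanone. One asymmetric transfer hydrogenation cascade, run last, removes the C4 oxygen and fixes C3 by dynamic kinetic resolution.
2. The isoflavanone is cut at C3–C1′. The chromanone α-carbon acts as an electrophile (trivalent-iodine enolonium) and takes a C–H position of 1,2,3,4-tetramethoxybenzene, so two natural nucleophiles are joined.
3. The enolonium comes from the bis-trimethylsilyl derivative of 7-hydroxy-8-methoxychroman-4-one. One silylation makes the enol ether and masks the phenol.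
4. The chromanone comes from 2-methoxyresorcinol and 3-chloropropanoic acid.
5. Rings A and B are bought. Ring C is the only ring formed, in step 1.

Assumption: the SMILES reads as 3S (priority C2 > C1′ > C4 > H), and operations run in one flask without isolation count as one step.

## Route

Step 1
Reactants: 1 2-methoxybenzene-1,3-diol (2-methoxyresorcinol); 2 3-chloropropanoic acid
Product: 4 7-hydroxy-8-methoxychroman-4-one, via chloropropiophenone 3 (not isolated)
Conditions: TfOH (4 equiv), neat, 80 °C, 1 h; cooled mixture run into excess 2 M aq NaOH, 0 °C → rt, 2 h; aq HCl to pH 2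
Reagents that add atoms: none
Why: Friedel–Crafts acylation in TfOH goes at C4 of 1 (ortho to one OH, para to the other, C4 and C6 being equivalent), and cold NaOH then closes ring C by intramolecular Williamson O-alkylation (or elimination/oxa-Michael addition) through the only phenoxide that can reach the chloride.

Step 2
Reactants: 4 7-hydroxy-8-methoxychroman-4-one
Product: 5 8-methoxy-4,7-bis(trimethylsilyloxy)-2H-chromene
Conditions: TMSOTf (2.5 equiv), Et3N (3.5 equiv), CH2Cl2, 0 °C → rt; pentane trituration and filtration, no aqueous work-up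
Reagents that add atoms: trimethylsilyl triflate, C[Si](C)(C)OS(=O)(=O)C(F)(F)F
Why: Soft enolisation (silyl triflate/amine silyl enol ether formation) converts the ketone into its only possible enol ether (C3=C4) without the strong base that would open ring C by retro-oxa-Michael reaction, and it silylates the 7-OH in the same operation.

Step 3
Reactants: 5 8-methoxy-4,7-bis(trimethylsilyloxy)-2H-chromene; 6 [hydroxy(tosyloxy)iodo]benzene (Koser's reagent); 7 1,2,3,4-tetramethoxybenzene
Product: 10 rac-7-hydroxy-8-methoxy-3-(2,3,4,5-tetramethoxyphenyl)chroman-4-one, via enolonium tosylate 8 (not isolated), via silyl-protected isoflavanone 9 (not isolated)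
Conditions: 6 (1.05 equiv), BF3·OEt2 (1.5 equiv, Lewis acid promoter), CH2Cl2, −78 °C; 5 added dropwise, 10 min; then 7 (3 equiv, excess recovered), −78 °C → rt; aq NaHCO3, then 1 M HCl/THF
Reagents that add atoms: none
Why: Proposed new method: adding enol silane 5 to PhI(OH)OTs/BF3·OEt2 at −78 °C gives the O-bound trivalent-iodine enolate 8, whose C3 is now electrophilic (enolonium umpolung), and the only free CH position of electron-rich arene 7 (C5 and C6 are equivalent) attacks C3 in an SN2′-type Friedel–Crafts step that expels PhI and TsOH, so two natural nucleophiles are joined without prefunctionalising ring B; the closest known reaction type is the two-stage enolonium α-arylation of ketone silyl enol ethers with indoles, pyrroles, thiophenes and alkoxyarenes, stretched here to a chromanone with a β-oxygen and to a tetraalkoxybenzene, and C3 is formed racemic on purpose because it is epimerisable and is fixed in step 4.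

Step 4
Reactants: 10 rac-7-hydroxy-8-methoxy-3-(2,3,4,5-tetramethoxyphenyl)chroman-4-one
Product: 13 (3S)-8-methoxy-3-(2,3,4,5-tetramethoxyphenyl)chroman-7-ol (target), via cis-isoflavan-4-ol 11 (not isolated), via para-quinone methide 12 (not isolated)
Conditions: RuCl[(S,S)-TsDPEN](p-cymene) (3 mol %), HCO2H/Et3N (5:2), EtOAc, 25 °C until 10 is consumed, then 60 °C
Reagents that add atoms: none
Why: This is a Noyori–Ikariya asymmetric transfer hydrogenation under dynamic kinetic resolution followed by quinone-methide deoxygenation, in which Et3N racemises 10 through its enol, the (S,S)-catalyst reduces only the (3S)-ketone from the face anti to ring B to give the 4S carbinol (same sense as acetophenone to (S)-1-phenylethanol), that is cis-(3S,4S)-11, and on warming the free 7-OH expels the 4-OH as water to give 12, which takes a second hydride from Ru–H at C4 (1,6-reduction), so C3 stays S and C4 becomes CH2.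

## Compound list
1 | 2-methoxybenzene-1,3-diol | COc1c(O)cccc1O | starting material
2 | 3-chloropropanoic acid | OC(=O)CCCl | starting material
3 | 3-chloro-1-(2,4-dihydroxy-3-methoxyphenyl)propan-1-one | COc1c(O)ccc(C(=O)CCCl)c1O | intermediate
4 | 7-hydroxy-8-methoxychroman-4-one | COc1c(O)ccc2C(=O)CCOc12 | intermediate
5 | 8-methoxy-4,7-bis(trimethylsilyloxy)-2H-chromene | COc1c(O[Si](C)(C)C)ccc2C(O[Si](C)(C)C)=CCOc12 | intermediate
6 | [hydroxy(tosyloxy)iodo]benzene (Koser's reagent) | OI(OS(=O)(=O)c1ccc(C)cc1)c1ccccc1 | starting material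
7 | 1,2,3,4-tetramethoxybenzene | COc1ccc(OC)c(OC)c1OC | starting material
8 | [8-methoxy-7-(trimethylsilyloxy)-2H-chromen-4-yl]oxy(phenyl)(tosyloxy)-λ3-iodane (enolonium species) | COc1c(O[Si](C)(C)C)ccc2C(OI(OS(=O)(=O)c3ccc(C)cc3)c3ccccc3)=CCOc12 | intermediate
9 | rac-8-methoxy-3-(2,3,4,5-tetramethoxyphenyl)-7-(trimethylsilyloxy)chroman-4-one | COc1cc(C2COc3c(ccc(O[Si](C)(C)C)c3OC)C2=O)c(OC)c(OC)c1OC | intermediate
10 | rac-7-hydroxy-8-methoxy-3-(2,3,4,5-tetramethoxyphenyl)chroman-4-one | COc1cc(C2COc3c(ccc(O)c3OC)C2=O)c(OC)c(OC)c1OC | intermediate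
11 | (3S,4S)-8-methoxy-3-(2,3,4,5-tetramethoxyphenyl)chroman-4,7-diol (cis) | COc1cc([C@H]2COc3c(ccc(O)c3OC)[C@H]2O)c(OC)c(OC)c1OC | intermediate
12 | (3S)-8-methoxy-3-(2,3,4,5-tetramethoxyphenyl)-2,3-dihydro-7H-chromen-7-one (para-quinone methide) | O=C1C=CC2=C[C@@H](c3cc(OC)c(OC)c(OC)c3OC)COC2=C1OC | intermediate
13 | (3S)-8-methoxy-3-(2,3,4,5-tetramethoxyphenyl)chroman-7-ol | COc1cc([C@H]2COc3c(ccc(O)c3OC)C2)c(OC)c(OC)c1OC | target

## Step count and risks
Total steps: 4. Longest linear sequence: 4 (1 → 4 → 5 → 10 → 13).

**Step 3 (highest risk).**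
- Enolonium 8 may lose a C2 proton to give the chromone.
- It may collapse to the α-tosyloxy ketone.
- It may oxidise 7 or ring A by electron transfer.
- Any isoflavone formed by over-oxidation does no harm, because the step 4 catalyst reduces it back to 10.
- Fallback, from 5 and 7, returning at 9: the same electrophilic C3 is used as an α-halo ketone in a metal-catalysed cross-coupling instead of a metal-free arene attack.
  - NBS (THF, −78 °C, non-aqueous work-up) converts 5 into 3-bromo-8-methoxy-7-(trimethylsilyloxy)chroman-4-one F1.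
  - Separately, 7 is ortho-lithiated (n-BuLi, TMEDA, THF, 0 °C) to (2,3,4,5-tetramethoxyphenyl)lithium F2.
  - ZnCl2 transmetalates this to (2,3,4,5-tetramethoxyphenyl)zinc chloride F3.
  - A radical-type Negishi α-arylation of F1 with F3 (NiCl2·glyme, 4,4′-di-tert-butyl-2,2′-bipyridine, THF, −30 °C) gives 9. The acidic work-up of step 3 turns 9 into 10.

**Step 4.**
- The cascade may stop at 11.
- Quinone methide 12 may tautomerise to the achiral isoflav-3-ene, which costs yield or ee.
- Fallback, from 10, returning at 13: the alkene is made on purpose and the stereocentre is set by hydrogenation.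
  - NaBH4 (MeOH, 0 °C) gives racemic 8-methoxy-3-(2,3,4,5-tetramethoxyphenyl)chroman-4,7-diol F4 as a cis/trans mixture.
  - Catalytic TsOH (toluene, 80 °C) dehydrates it to 8-methoxy-3-(2,3,4,5-tetramethoxyphenyl)-2H-chromen-7-ol F5.
  - Asymmetric hydrogenation with [Ir(cod)(tBu-PHOX)]BArF (H2 50 bar, CH2Cl2) gives 13. The ligand enantiomer that gives 3S is picked by a test run on F5.

**Step 1.**
- Hot TfOH may cleave the crowded methyl ether or give a poor mass balance.
- Fallback, from 1, returning at 4: the O–C2 bond is made first and the aryl–carbonyl bond last.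
  - Excess 1 and acrylonitrile (catalytic benzyltrimethylammonium hydroxide, reflux) give 3-(3-hydroxy-2-methoxyphenoxy)propanenitrile F6 by oxa-Michael addition.
  - An intramolecular Houben–Hoesch cyclisation (TfOH/TFA, rt) closes ortho to the ether oxygen and para to the OH, giving 7-hydroxy-8-methoxychroman-4-imine F7.
  - Water hydrolyses F7 to 4.

## Further compounds
F1 | step 3 | 3-bromo-8-methoxy-7-(trimethylsilyloxy)chroman-4-one | COc1c(O[Si](C)(C)C)ccc2C(=O)C(Br)COc12
F2 | step 3 | (2,3,4,5-tetramethoxyphenyl)lithium | [Li]c1cc(OC)c(OC)c(OC)c1OC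
F3 | step 3 | (2,3,4,5-tetramethoxyphenyl)zinc chloride | Cl[Zn]c1cc(OC)c(OC)c(OC)c1OC
F4 | step 4 | racemic 8-methoxy-3-(2,3,4,5-tetramethoxyphenyl)chroman-4,7-diol (cis/trans mixture) | COc1cc(C2COc3c(ccc(O)c3OC)C2O)c(OC)c(OC)c1OC
F5 | step 4 | 8-methoxy-3-(2,3,4,5-tetramethoxyphenyl)-2H-chromen-7-ol | COc1cc(C2=Cc3ccc(O)c(OC)c3OC2)c(OC)c(OC)c1OC
F6 | step 1 | 3-(3-hydroxy-2-methoxyphenoxy)propanenitrile | COc1c(O)cccc1OCCC#N
F7 | step 1 | 7-hydroxy-8-methoxychroman-4-imine | COc1c(O)ccc2C(=N)CCOc12
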